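**Assumption:** the SMILES is read as the (4R) side-chain centre and the (1R,4R,5R,6S) oxabicycle (crispatone-type skeleton); (S)-but-3-yn-2-ol of ≥98% ee is the only source of chirality.

## Retrosynthetic overview

1. The oxirane is installed last by substrate-controlled epoxidation of a cyclohexadiene, after oxidation of the side-chain carbinol to the ethyl ketone.
2. The cyclohexadiene (only carbocycle) comes from thermal disrotatory 6π-electrocyclisation of a (2E,4Z,6E,8E)-tetraenyl pyranone.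
3. The tetraene comes from Negishi coupling of a (Z)-iododienyl pyranone with a dienylzirconium made by hydrozirconation of a chiral enynol.
4. The iodide arm is built from propargyl alcohol (carbomagnesiation, Wittig), then dianion aldol, oxidation, lactonisation and O-methylation form the pyranone. The enynol arm comes from (S)-but-3-yn-2-ol by allenylzinc addition to propanal (chirality relay), C-methylation, hydrozirconation–iodination and Sonogashira coupling.
5. Ring order: pyranone first, cyclohexadiene second, oxirane last.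

## Route

**Step 1**
Reactants: 1 prop-2-yn-1-ol
Product: 3 (Z)-3-iodo-2-methylprop-2-en-1-ol, via alkenylmagnesium alkoxide 2 (not isolated)
Conditions: MeMgBr (3 equiv), CuI (10 mol%), THF/Et2O, −10 °C → rt; then I2, −10 °C; aqueous work-up
Reagents that add atoms: methylmagnesium bromide C[Mg]Br; iodine II
Why: Copper-catalysed anti-carbomagnesiation of the propargylic alkoxide (Duboudin reaction) puts magnesium cis to CH2O in a five-membered chelate, and iodinolysis with retention gives the (Z)-vinyl iodide.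

**Step 2**
Reactants: 3 (Z)-3-iodo-2-methylprop-2-en-1-ol; 4 2-(triphenylphosphoranylidene)propanal
Product: 6 (2E,4Z)-5-iodo-2,4-dimethylpenta-2,4-dienal, via (Z)-3-iodo-2-methylprop-2-enal 5 (not isolated)
Conditions: activated MnO2, CH2Cl2, rt; filter; then 4 (1.1 equiv), PhMe, 60 °C, dark
Reagents that add atoms: none
Why: Allylic oxidation with MnO2 followed by Wittig olefination with the stabilised formyl ylide gives the (E)-enal and leaves the (Z)-iodoalkene untouched.

**Step 3**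
Reactants: 6 (2E,4Z)-5-iodo-2,4-dimethylpenta-2,4-dienal; 7 methyl 2-methyl-3-oxopentanoate
Product: 9 methyl (6E,8Z)-5-hydroxy-9-iodo-2,4,6,8-tetramethyl-3-oxonona-6,8-dienoate (diastereomer mixture), via ketoester dianion 8 (not isolated)
Conditions: 7 (1.3 equiv), NaH, THF, 0 °C; n-BuLi, 0 °C; then 6, −78 °C; 1 M HCl quench
Reagents that add atoms: none
Why: The γ-carbanion of the Weiler dianion adds 1,2 to the enal at −78 °C (dianion aldol addition), and the three new sp3 centres are irrelevant because all are lost in steps 4 and 5.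

**Step 4**
Reactants: 9 methyl (6E,8Z)-5-hydroxy-9-iodo-2,4,6,8-tetramethyl-3-oxonona-6,8-dienoate
Product: 10 methyl (6E,8Z)-9-iodo-2,4,6,8-tetramethyl-3,5-dioxonona-6,8-dienoate
Conditions: Dess–Martin periodinane, CH2Cl2, 0 °C → rt
Reagents that add atoms: none
Why: Dess–Martin oxidation converts the allylic secondary alcohol into the β,δ-diketo ester under neutral conditions that do not touch the vinyl iodide.

**Step 5**
Reactants: 10 methyl (6E,8Z)-9-iodo-2,4,6,8-tetramethyl-3,5-dioxonona-6,8-dienoate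
Product: 11 4-hydroxy-6-[(2E,4Z)-5-iodo-4-methylpenta-2,4-dien-2-yl]-3,5-dimethyl-2H-pyran-2-one
Conditions: DBU, PhMe, 60 °C
Reagents that add atoms: none
Why: DBU enolises the triketide and the dienone enol oxygen acylates intramolecularly on the methyl ester (lactonisation) to close the 4-hydroxy-2-pyranone.

**Step 6**
Reactants: 11 4-hydroxy-6-[(2E,4Z)-5-iodo-4-methylpenta-2,4-dien-2-yl]-3,5-dimethyl-2H-pyran-2-one
Product: 12 2-[(2E,4Z)-5-iodo-4-methylpenta-2,4-dien-2-yl]-6-methoxy-3,5-dimethyl-4H-pyran-4-one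
Conditions: MeOTf, CH2Cl2, rt; aq. NaHCO3 work-up
Reagents that add atoms: methyl trifluoromethanesulfonate COS(=O)(=O)C(F)(F)F
Why: The hard methylating agent alkylates the more nucleophilic lactone carbonyl oxygen (Beak-type O-methylation), which after proton loss gives the 2-methoxy-4-pyranone.

**Step 7**
Reactants: 13 (S)-but-3-yn-2-ol
Product: 14 (S)-but-3-yn-2-yl methanesulfonate
Conditions: MsCl, Et3N, CH2Cl2, −78 → 0 °C
Reagents that add atoms: methanesulfonyl chloride CS(=O)(=O)Cl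
Why: O-Sulfonylation of the secondary alcohol proceeds with retention at carbon.

**Step 8**
Reactants: 14 (S)-but-3-yn-2-yl methanesulfonate; 15 propanal
Product: 17 (3S,4R)-4-methylhex-5-yn-3-ol, via allenylzinc mesylate 16 (not isolated)
Conditions: Pd(OAc)2 (5 mol%), PPh3 (5 mol%), Et2Zn (3 equiv), THF, −78 → −20 °C; then 1 M HCl
Reagents that add atoms: none
Why: In this Marshall propargylation zerovalent palladium displaces the mesylate anti (SN2′), Et2Zn transmetalates to a configurationally defined allenylzinc, and cyclic SE2′ addition to propanal relays the butynol centre (net inversion) into the (4R) methyl centre with the anti carbinol; the minor syn carbinol epimer is removed by chromatography or converges in step 13.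

**Step 9**
Reactants: 17 (3S,4R)-4-methylhex-5-yn-3-ol
Product: 19 (3S,4R)-4-methylhept-5-yn-3-ol, via dilithio alkynolate 18 (not isolated)
Conditions: n-BuLi (2.1 equiv), THF, −78 → −30 °C; MeI (1.05 equiv), −78 → 0 °C; aqueous work-up
Reagents that add atoms: iodomethane CI
Why: The acetylide carbon of the dilithio species is far more nucleophilic than the lithium alkoxide, so one equivalent of MeI C-methylates selectively (acetylide alkylation).

**Step 10**
Reactants: 19 (3S,4R)-4-methylhept-5-yn-3-ol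
Product: 21 (3S,4R,5E)-6-iodo-4-methylhept-5-en-3-ol, via alkenylzirconocene 20 (not isolated)
Conditions: Cp2Zr(H)Cl (2.5 equiv), THF, rt → 45 °C; then I2, 0 °C; dilute HCl work-up
Reagents that add atoms: iodine II
Why: syn-Hydrozirconation puts zirconium on the less hindered methyl-bearing alkyne carbon (equilibrated by excess Cp2Zr(H)Cl), and iododezirconation with retention gives the (E)-trisubstituted vinyl iodide.

**Step 11**
Reactants: 21 (3S,4R,5E)-6-iodo-4-methylhept-5-en-3-ol; 22 propyne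
Product: 23 (3S,4R,5E)-4,6-dimethylnon-5-en-7-yn-3-ol
Conditions: propyne (excess), Pd(PPh3)2Cl2 (3 mol%), CuI (6 mol%), i-Pr2NH, THF, rt
Reagents that add atoms: none
Why: Sonogashira coupling proceeds with retention of alkene geometry and tolerates the free hydroxyl.

**Step 12**
Reactants: 23 (3S,4R,5E)-4,6-dimethylnon-5-en-7-yn-3-ol; 12 2-[(2E,4Z)-5-iodo-4-methylpenta-2,4-dien-2-yl]-6-methoxy-3,5-dimethyl-4H-pyran-4-one
Product: 27 2-{(1R,6S)-6-[(2E,4R,5S)-5-hydroxy-4-methylhept-2-en-2-yl]-1,3,5-trimethylcyclohexa-2,4-dien-1-yl}-6-methoxy-3,5-dimethyl-4H-pyran-4-one, via dienylzirconocene 24 (not isolated), via dienylzinc chloride 25 (not isolated), via tetraene 26 (not isolated)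
Conditions: 23 (1.2 equiv), Cp2Zr(H)Cl (2.2 equiv per 23), THF, rt → 40 °C; ZnCl2, 0 °C; 12, Pd(PPh3)4 (5 mol%), rt, dark; dilute HCl wash; crude in PhMe, 80 °C, dark
Reagents that add atoms: none
Why: syn-Hydrozirconation (Zr on the methyl-bearing carbon), transmetalation to zinc and Negishi coupling with retention give the (2E,4Z,6E,8E)-tetraene, whose (E,Z,E)-triene closes by thermal disrotatory 6π-electrocyclisation with pyranone and side chain cis; the sense of closure is biased only by the remote (4R,5S) side-chain centres, so a low diastereomer ratio is expected and the (1R,6S) isomer is separated from its (1S,6R) diastereomer by chromatography.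

**Step 13**
Reactants: 27 2-{(1R,6S)-6-[(2E,4R,5S)-5-hydroxy-4-methylhept-2-en-2-yl]-1,3,5-trimethylcyclohexa-2,4-dien-1-yl}-6-methoxy-3,5-dimethyl-4H-pyran-4-one
Product: 28 2-methoxy-3,5-dimethyl-6-{(1R,6S)-1,3,5-trimethyl-6-[(2E,4R)-4-methyl-5-oxohept-2-en-2-yl]cyclohexa-2,4-dien-1-yl}-4H-pyran-4-one
Conditions: Dess–Martin periodinane, pyridine, CH2Cl2, 0 °C
Reagents that add atoms: none
Why: Buffered Dess–Martin oxidation gives the ethyl ketone without epimerising the α-methyl centre or moving the β,γ-alkene into conjugation.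

**Step 14**
Reactants: 28 2-methoxy-3,5-dimethyl-6-{(1R,6S)-1,3,5-trimethyl-6-[(2E,4R)-4-methyl-5-oxohept-2-en-2-yl]cyclohexa-2,4-dien-1-yl}-4H-pyran-4-one
Product: 29 2-methoxy-3,5-dimethyl-6-{(1R,4R,5R,6S)-2,4,6-trimethyl-5-[(2E,4R)-4-methyl-5-oxohept-2-en-2-yl]-7-oxabicyclo[4.1.0]hept-2-en-4-yl}-4H-pyran-4-one
Conditions: DMDO (1.0 equiv), acetone, −40 → −20 °C
Reagents that add atoms: dimethyldioxirane CC1(C)OO1
Why: Neutral electrophilic epoxidation attacks the electron-rich diene at the alkene next to the tertiary CH (the other diene alkene is flanked by the quaternary carbon) from the face anti to the adjacent side chain, so both oxirane centres are set by substrate control.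

## Compound list

1 | prop-2-yn-1-ol (propargyl alcohol) | C#CCO | starting material
2 | bromomagnesium (Z)-3-(bromomagnesio)-2-methylprop-2-en-1-olate | Br[Mg]OC/C(C)=C\[Mg]Br | intermediate
3 | (Z)-3-iodo-2-methylprop-2-en-1-ol | OC/C(C)=C\I | intermediate
4 | 2-(triphenylphosphoranylidene)propanal | CC(C=O)=P(c1ccccc1)(c1ccccc1)c1ccccc1 | starting material
5 | (Z)-3-iodo-2-methylprop-2-enal | O=C/C(C)=C\I | intermediate
6 | (2E,4Z)-5-iodo-2,4-dimethylpenta-2,4-dienal | O=C/C(C)=C/C(C)=C\I | intermediate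
7 | methyl 2-methyl-3-oxopentanoate (racemic) | CCC(=O)C(C)C(=O)OC | starting material
8 | sodium lithium dianion (bis-enolate) of methyl 2-methyl-3-oxopentanoate | [Na+].[Li+].CC=C([O-])C(C)=C([O-])OC | intermediate
9 | methyl (6E,8Z)-5-hydroxy-9-iodo-2,4,6,8-tetramethyl-3-oxonona-6,8-dienoate (diastereomer mixture at C2, C4, C5) | COC(=O)C(C)C(=O)C(C)C(O)/C(C)=C/C(C)=C\I | intermediate
10 | methyl (6E,8Z)-9-iodo-2,4,6,8-tetramethyl-3,5-dioxonona-6,8-dienoate | COC(=O)C(C)C(=O)C(C)C(=O)/C(C)=C/C(C)=C\I | intermediate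
11 | 4-hydroxy-6-[(2E,4Z)-5-iodo-4-methylpenta-2,4-dien-2-yl]-3,5-dimethyl-2H-pyran-2-one | O=c1oc(/C(C)=C/C(C)=C\I)c(C)c(O)c1C | intermediate
12 | 2-[(2E,4Z)-5-iodo-4-methylpenta-2,4-dien-2-yl]-6-methoxy-3,5-dimethyl-4H-pyran-4-one | COc1oc(/C(C)=C/C(C)=C\I)c(C)c(=O)c1C | intermediate
13 | (S)-but-3-yn-2-ol | C[C@H](O)C#C | starting material
14 | (S)-but-3-yn-2-yl methanesulfonate | C[C@H](OS(C)(=O)=O)C#C | intermediate
15 | propanal | CCC=O | starting material
16 | [(M)-buta-1,2-dien-1-yl]zinc methanesulfonate (axially chiral allenylzinc) | CC([H])=[C@]=C([H])[Zn]OS(C)(=O)=O | intermediate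
17 | (3S,4R)-4-methylhex-5-yn-3-ol | CC[C@H](O)[C@H](C)C#C | intermediate
18 | lithium (3S,4R)-6-lithio-4-methylhex-5-yn-3-olate | CC[C@H](O[Li])[C@H](C)C#C[Li] | intermediate
19 | (3S,4R)-4-methylhept-5-yn-3-ol | CC[C@H](O)[C@H](C)C#CC | intermediate
20 | (3S,4R,5E)-6-[chlorobis(cyclopentadienyl)zirconio]-4-methylhept-5-en-3-ol, O-bound to Cp2ZrCl | CC[C@H](O[Zr](Cl)(C1C=CC=C1)C1C=CC=C1)[C@H](C)/C=C(\C)[Zr](Cl)(C1C=CC=C1)C1C=CC=C1 | intermediate
21 | (3S,4R,5E)-6-iodo-4-methylhept-5-en-3-ol | CC[C@H](O)[C@H](C)/C=C(\C)I | intermediate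
22 | propyne | CC#C | starting material
23 | (3S,4R,5E)-4,6-dimethylnon-5-en-7-yn-3-ol | CC[C@H](O)[C@H](C)/C=C(\C)C#CC | intermediate
24 | (3S,4R,5E,7E)-8-[chlorobis(cyclopentadienyl)zirconio]-4,6-dimethylnona-5,7-dien-3-ol, O-bound to Cp2ZrCl | CC[C@H](O[Zr](Cl)(C1C=CC=C1)C1C=CC=C1)[C@H](C)/C=C(\C)/C=C(\C)[Zr](Cl)(C1C=CC=C1)C1C=CC=C1 | intermediate
25 | (3S,4R,5E,7E)-8-(chlorozincio)-4,6-dimethylnona-5,7-dien-3-ol, O-bound to Cp2ZrCl | CC[C@H](O[Zr](Cl)(C1C=CC=C1)C1C=CC=C1)[C@H](C)/C=C(\C)/C=C(\C)[Zn]Cl | intermediate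
26 | 2-[(2E,4Z,6E,8E,10R,11S)-11-hydroxy-4,6,8,10-tetramethyltrideca-2,4,6,8-tetraen-2-yl]-6-methoxy-3,5-dimethyl-4H-pyran-4-one | CC[C@H](O)[C@H](C)/C=C(\C)/C=C(\C)/C=C(/C)\C=C(/C)c1oc(OC)c(C)c(=O)c1C | intermediate
27 | 2-{(1R,6S)-6-[(2E,4R,5S)-5-hydroxy-4-methylhept-2-en-2-yl]-1,3,5-trimethylcyclohexa-2,4-dien-1-yl}-6-methoxy-3,5-dimethyl-4H-pyran-4-one | CC[C@H](O)[C@H](C)/C=C(\C)[C@H]1C(C)=CC(C)=C[C@@]1(C)c1oc(OC)c(C)c(=O)c1C | intermediate
28 | 2-methoxy-3,5-dimethyl-6-{(1R,6S)-1,3,5-trimethyl-6-[(2E,4R)-4-methyl-5-oxohept-2-en-2-yl]cyclohexa-2,4-dien-1-yl}-4H-pyran-4-one | CCC(=O)[C@H](C)/C=C(\C)[C@H]1C(C)=CC(C)=C[C@@]1(C)c1oc(OC)c(C)c(=O)c1C | intermediate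
29 | 2-methoxy-3,5-dimethyl-6-{(1R,4R,5R,6S)-2,4,6-trimethyl-5-[(2E,4R)-4-methyl-5-oxohept-2-en-2-yl]-7-oxabicyclo[4.1.0]hept-2-en-4-yl}-4H-pyran-4-one | CCC(=O)[C@H](C)/C=C(\C)[C@H]1[C@]2(C)O[C@@H]2C(C)=C[C@@]1(C)c1oc(OC)c(C)c(=O)c1C | target

## Step count and risks

Total steps: 14. Longest linear sequence: 9 (steps 1–6, then 12–14); the enynol arm is 5 steps (7–11).

**Most likely to fail, in order:**

**Step 12.** The hydrozirconation regiochemistry cannot be checked in the pot, residual Cp2Zr(H)Cl can reduce the pyranone or the iodide, and the ring closure has little facial bias. The fallback makes and purifies the nucleophile first. It sets out from enyne 23: copper-catalysed syn-hydroboration (CuCl, Xantphos, NaOt-Bu, B2pin2, MeOH, THF, rt) gives (3S,4R,5E,7Z)-4,6-dimethyl-8-(4,4,5,5-tetramethyl-1,3,2-dioxaborolan-2-yl)nona-5,7-dien-3-ol F1. Suzuki–Miyaura coupling of this boronate with iodide 12 (Pd(PPh3)4, aq. K3PO4, THF, rt, dark) comes back to the route at tetraene 26, which is heated as in step 12. The low diastereomer ratio of the closure is not cured by this; the unwanted (1S,6R) isomer is lost in either variant.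

**Step 14.** DMDO may also attack the side-chain trisubstituted alkene of 28, or give some syn-epoxide. The fallback moves the epoxidation in front of the ketone oxidation and shields the side-chain alkene with a bulky silyl ether. It sets out from alcohol 27: TIPSOTf and 2,6-lutidine (CH2Cl2, −78 °C) give 2-methoxy-3,5-dimethyl-6-{(1R,6S)-1,3,5-trimethyl-6-[(2E,4R,5S)-4-methyl-5-(triisopropylsilyloxy)hept-2-en-2-yl]cyclohexa-2,4-dien-1-yl}-4H-pyran-4-one F2. DMDO (acetone, −40 °C) then gives 2-methoxy-3,5-dimethyl-6-{(1R,4R,5R,6S)-2,4,6-trimethyl-5-[(2E,4R,5S)-4-methyl-5-(triisopropylsilyloxy)hept-2-en-2-yl]-7-oxabicyclo[4.1.0]hept-2-en-4-yl}-4H-pyran-4-one F3. TBAF buffered with AcOH (THF, 0 °C) gives 2-{(1R,4R,5R,6S)-5-[(2E,4R,5S)-5-hydroxy-4-methylhept-2-en-2-yl]-2,4,6-trimethyl-7-oxabicyclo[4.1.0]hept-2-en-4-yl}-6-methoxy-3,5-dimethyl-4H-pyran-4-one F4. Pyridine-buffered Dess–Martin oxidation of this epoxy alcohol comes back to the route at target 29.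

**Step 2.** The (Z)-β-iodoenal 5 may isomerise or over-homologate during the warm Wittig reaction with the formyl ylide. The fallback sets out from alcohol 3: MnO2 oxidation, then ethyl 2-(triphenylphosphoranylidene)propanoate at rt, gives ethyl (2E,4Z)-5-iodo-2,4-dimethylpenta-2,4-dienoate F5. DIBAL-H (CH2Cl2, −78 °C) reduces it to (2E,4Z)-5-iodo-2,4-dimethylpenta-2,4-dien-1-ol F6, and MnO2 oxidation of this dienol comes back to the route at dienal 6.

## Further compounds

F1 | step 12 | (3S,4R,5E,7Z)-4,6-dimethyl-8-(4,4,5,5-tetramethyl-1,3,2-dioxaborolan-2-yl)nona-5,7-dien-3-ol | CC[C@H](O)[C@H](C)/C=C(\C)/C=C(\C)B1OC(C)(C)C(C)(C)O1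
F2 | step 14 | 2-methoxy-3,5-dimethyl-6-{(1R,6S)-1,3,5-trimethyl-6-[(2E,4R,5S)-4-methyl-5-(triisopropylsilyloxy)hept-2-en-2-yl]cyclohexa-2,4-dien-1-yl}-4H-pyran-4-one | CC[C@H](O[Si](C(C)C)(C(C)C)C(C)C)[C@H](C)/C=C(\C)[C@H]1C(C)=CC(C)=C[C@@]1(C)c1oc(OC)c(C)c(=O)c1C
F3 | step 14 | 2-methoxy-3,5-dimethyl-6-{(1R,4R,5R,6S)-2,4,6-trimethyl-5-[(2E,4R,5S)-4-methyl-5-(triisopropylsilyloxy)hept-2-en-2-yl]-7-oxabicyclo[4.1.0]hept-2-en-4-yl}-4H-pyran-4-one | CC[C@H](O[Si](C(C)C)(C(C)C)C(C)C)[C@H](C)/C=C(\C)[C@H]1[C@]2(C)O[C@@H]2C(C)=C[C@@]1(C)c1oc(OC)c(C)c(=O)c1C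
F4 | step 14 | 2-{(1R,4R,5R,6S)-5-[(2E,4R,5S)-5-hydroxy-4-methylhept-2-en-2-yl]-2,4,6-trimethyl-7-oxabicyclo[4.1.0]hept-2-en-4-yl}-6-methoxy-3,5-dimethyl-4H-pyran-4-one | CC[C@H](O)[C@H](C)/C=C(\C)[C@H]1[C@]2(C)O[C@@H]2C(C)=C[C@@]1(C)c1oc(OC)c(C)c(=O)c1C
F5 | step 2 | ethyl (2E,4Z)-5-iodo-2,4-dimethylpenta-2,4-dienoate | CCOC(=O)/C(C)=C/C(C)=C\I
F6 | step 2 | (2E,4Z)-5-iodo-2,4-dimethylpenta-2,4-dien-1-ol | OC/C(C)=C/C(C)=C\I
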